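Conventions: geranyl = (2E)-3,7-dimethylocta-2,6-dien-1-yl; MOM = methoxymethyl. Ring atoms carry flavanone numbers (O1, C2, C3, C4, C4a, C5–C8, C8a; ring B primed).

## The problem

Nymphaeol A (16) is a flavanone. A phloroglucinol ring A is fused through C4a and C8a to the dihydropyranone ring C, which carries the catechol ring B at C2, and a geranyl chain sits on C6 between the C5 and C7 hydroxyls. There is a single stereocentre, C2 (S), a benzylic aryl ether carbon β to the C4 ketone; no other element of the structure can direct it, so a reagent or catalyst must set it. That centre is erased whenever ring C opens by retro-oxa-Michael reaction to the 2'-hydroxychalcone, so it is best set late and kept away from base. The geranyl chain must end on C6 and not on C8, a distinction that direct C-alkylation of phloroglucinol ketones does not make cleanly. The two trisubstituted alkenes exclude hydrogenolysis and strong protic or Lewis acids (which would cyclise the chain onto O5 or O7 to a chroman), and the catechol is easily oxidised, so four phenols need protection that leaves under mild acid. Two features open the route. First, C4 is an aryl ketone carbon on C4a with O1 on the neighbouring C8a; if C4 is drawn as an aldehyde and O1 carries C2=C3 as a 1-arylvinyl group, the C3–C4 bond and the new C2–H bond are exactly what addition of a formyl C–H across that alkene creates. Second, the geranyl group is para to O1, so ring A before formylation is a symmetric phenol derivative whose two open positions are equivalent.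

## Retrosynthesis

**16 ⇒ 15.** The four phenolic O–H bonds are traced back to MOM ethers in the tetra-MOM flavanone 15. Benzyl ethers would need hydrogenolysis, which the geranyl alkenes forbid, and methyl ethers would need boron halides. MOM ethers also direct the two lithiations used earlier. The forward step has to be an acidic methanolysis mild enough to leave the chain and C2 alone.

**15 ⇒ 14.** The C3–C4 bond is cut together with the C2–H bond, giving the achiral aldehyde 14 in which O1 bears the 1-arylvinyl group. Cutting O1–C2 instead leads to a chalcone whose oxa-Michael closure is reversible and hard to render enantioselective; cutting C2–C1' leads to a chromone and is kept in reserve. Aldehyde 14 has no ring C and no stereocentre. The forward reaction, a rhodium-catalysed intramolecular hydroacylation, must place the metal on the terminal alkene carbon and choose one alkene face. A free C5 hydroxyl was considered as a chelating group and rejected. A phenoxide-bound acyl metal is held on the C5 side of the acyl group, away from the alkene tethered through O1. Freeing that hydroxyl would also mean Lewis acid treatment of a compound that has an electron-rich enol ether six atoms from an aldehyde, an arrangement prone to Prins-type closure towards a flavylium ion. O5 therefore stays capped and the alkene itself guides the metal.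

**14 ⇒ 12.** The C4a–CHO bond is cut. In the vinyl ether 12 ring A is symmetric and its two open positions each lie between a MOM ether and the enol ether oxygen, so directed ortho-lithiation (aryllithium 13) and formylation can give only one ring-A product. Formylating before the vinyl ether is made was set aside because an aldehyde would not survive carbonyl methylenation. The forward step needs lithiation on ring A, not ring B, and no addition of the base to the styrene-type alkene.

**12 ⇒ 11 ⇒ 7 + 10.** The C2=C3 methylene is traced back to the carbonyl oxygen of the aryl ester 11 (Petasis methylenation), and the ester to phenol 7 and acid 10 (Steglich esterification). This joins the ring A and ring B halves by the simplest possible bond and places O1, C2 and C1' in one operation. Copper-mediated O-alkenylation of the phenol is less established for 1-arylvinyl groups and is kept as a reserve. The methylenation must leave the trisubstituted alkenes and the acetals untouched.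

**7 ⇒ 6 ⇒ 3 + 4; 3 ⇒ 2 ⇒ 1.** The aryl–CH2 bond of the geranyl group is cut. The position of silyl ether 3 between the two MOM ethers is lithiated (aryllithium 5) and alkylated with geranyl bromide 4 to give 6, and fluoride then frees phenol 7. Friedel–Crafts geranylation of phloroglucinol 1 would give mixtures and chromans. The silyl group marks the oxygen that becomes O1; it enters after the bis-MOM phenol 2 is made from 1 in the only statistical step, placed on the cheapest material.

**10 ⇒ 9 ⇒ 8.** Acid 10 comes from 3,4-dihydroxybenzoic acid 8 by exhaustive methoxymethylation to 9 and saponification of the MOM ester.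

## Roads not taken

**Alternative 1:** Three bonds of ring C are cut (C4a–C4, C4–C3, O1–C2). Forward, PdCl2(PPh3)2, reduced in the flask to zerovalent palladium, joins 4-geranyl-2-iodo-3,5-bis(methoxymethoxy)phenol A2, CO and 4-ethynyl-1,2-bis(methoxymethoxy)benzene A3 by carbonylative coupling and 6-endo phenol addition. The product is 6-geranyl-5,7,3',4'-tetrakis(methoxymethoxy)flavone A1, which must then be reduced enantioselectively to 15.
- Merits: the convergence is high, the fragments are simple and the annulation is a known way to flavones.
- Weak points: the key step sets no stereocentre. C2 would come from a 1,4-reduction of a β,β-disubstituted vinylogous ester, a poor acceptor with little precedent for high selectivity; over-reduction at C4 and hydride or hydrogen reaching the geranyl alkenes are further risks. 5-exo closure to the aurone competes, and A2 needs electrophilic iodination beside the geranyl alkenes.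
- Comparison: the ring closure here is better precedented than the hydroacylation. Against that, the chosen plan sets the ring and C2 in one neutral step, needs no reduction and no CO, and has a similar step count.

**Alternative 2:** The O1–C8a bond is cut. CuI (copper monoiodide) with 1,10-phenanthroline and Cs2CO3 closes (1S,3S)-1-[3,4-bis(methoxymethoxy)phenyl]-3-[2-bromo-5-geranyl-4,6-bis(methoxymethoxy)phenyl]propane-1,3-diol A5 to (2S,4S)-6-geranyl-5,7,3',4'-tetrakis(methoxymethoxy)flavan-4-ol A4. Oxidation at C4 then gives 15.
- Merits: the C2–O bond is never broken, so a carbinol centre made earlier by reliable asymmetric reduction or aldol chemistry is carried through unchanged. In certainty of configuration this road is better than the chosen one.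
- Weak points: C4 must be held as an alcohol and reoxidised, two redox operations and a throwaway stereocentre. The electron-rich, ortho-substituted aryl bromide is a slow partner for copper and needs hot carbonate. The doubly ortho-alkoxy benzylic C4 carbinol can ionise or eliminate under those conditions. The bromide must be introduced beside the geranyl chain. The diol costs several more steps.
- Comparison: the chosen plan sets against the better stereochemical security a shorter, redox-neutral sequence and a symmetric ring-A precursor with no halide.

**Alternative 3:** Ring A is cut away entirely. Irradiation of (2S)-6-(2-diazoacetyl)-2-[3,4-bis(methoxymethoxy)phenyl]-2,3-dihydro-4H-pyran-4-one A7 with the siloxyalkyne triisopropyl{[(4E)-5,9-dimethyldeca-4,8-dien-1-yn-1-yl]oxy}silane A8 starts a Wolff shift (C8–C8a), a ketene–alkyne cycloaddition (C5–C6, C7–C8), ring opening and 6π closure (C4a–C5). The product is (2S)-7-O-triisopropylsilyl-3',4'-bis-O-(methoxymethyl)nymphaeol A A6.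
- Merits: the geranyl position and the distinction of O5 from O7 follow from the mechanism, and C2 can come from an asymmetric hetero-Diels–Alder reaction. On regiochemical certainty this road equals or beats any aromatic substitution.
- Weak points: A7 is a diazo ketone on a photoreactive cross-conjugated enone. A8 is a skipped enyne that isomerises easily. The cascade needs light and then heat. Two different deprotections follow. Overall an aromatic ring that can be bought is built in many steps.
- Comparison: the chosen plan obtains the same regiochemical certainty from the symmetry of 7 at much lower cost, but carries more risk in its single new step.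

Key step: step 10

Assumption: the sense of induction of the chiral bisphosphine cannot be predicted with confidence; one calibration run settles which antipode of MeO-BIPHEP is to be used.

## Route

Step 1
Reactants: 1 phloroglucinol
Product: 2 3,5-bis(methoxymethoxy)phenol
Conditions: MOMCl (2.0 equiv), i-Pr2NEt, THF/CH2Cl2, 0 °C to rt; chromatography
Reagents that add atoms: chloromethyl methyl ether, COCCl
Why: Statistical O-alkylation of a symmetric triphenol; with two equivalents the bis-ether should be the main component, it differs enough in polarity from the mono- and tris-ethers to be separated, and under-alkylated material can be recycled.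

Step 2
Reactants: 2 3,5-bis(methoxymethoxy)phenol
Product: 3 [3,5-bis(methoxymethoxy)phenoxy]triisopropylsilane
Conditions: TIPSCl, imidazole, DMF, rt
Reagents that add atoms: chlorotriisopropylsilane, CC(C)[Si](Cl)(C(C)C)C(C)C
Why: Standard silylation of the one free phenol; the bulky silyl ether survives n-BuLi and is a poor director for lithiation, which marks this oxygen as the future O1.

Step 3
Reactants: 3 [3,5-bis(methoxymethoxy)phenoxy]triisopropylsilane; 4 geranyl bromide
Product: 6 [4-geranyl-3,5-bis(methoxymethoxy)phenoxy]triisopropylsilane, via aryllithium 5 (not isolated)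
Conditions: n-BuLi, TMEDA, THF, 0 °C; CuBr·SMe2 (10 mol %), then 4, −30 °C to rt
Reagents that add atoms: none
Why: Directed ortho-metalation; the position between the two MOM ethers is the most acidic and doubly chelated while the positions next to the silyl ether are shielded, and copper-catalysed SN2 allylation with the primary allylic bromide should keep the E alkene and avoid SN2′ attack.

Step 4
Reactants: 6 [4-geranyl-3,5-bis(methoxymethoxy)phenoxy]triisopropylsilane
Product: 7 4-geranyl-3,5-bis(methoxymethoxy)phenol
Conditions: TBAF, THF, 0 °C
Reagents that add atoms: none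
Why: Fluoride desilylation of an aryl silyl ether; MOM ethers and alkenes are inert.

Step 5
Reactants: 8 3,4-dihydroxybenzoic acid
Product: 9 methoxymethyl 3,4-bis(methoxymethoxy)benzoate
Conditions: MOMCl (3.6 equiv), i-Pr2NEt, DMF, 0 °C to rt
Reagents that add atoms: chloromethyl methyl ether, COCCl
Why: Exhaustive methoxymethylation of both phenols and of the carboxylate, a routine protection of catechol acids.

Step 6
Reactants: 9 methoxymethyl 3,4-bis(methoxymethoxy)benzoate
Product: 10 3,4-bis(methoxymethoxy)benzoic acid
Conditions: LiOH, THF/MeOH/H2O, rt; then 1 M HCl to pH 4, 0 °C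
Reagents that add atoms: lithium hydroxide, [Li+].[OH-]
Why: Saponification of the MOM ester by acyl–oxygen cleavage; aryl MOM ethers are stable to base and to a brief cold acidification.

Step 7
Reactants: 7 4-geranyl-3,5-bis(methoxymethoxy)phenol; 10 3,4-bis(methoxymethoxy)benzoic acid
Product: 11 4-geranyl-3,5-bis(methoxymethoxy)phenyl 3,4-bis(methoxymethoxy)benzoate
Conditions: EDC·HCl, DMAP, CH2Cl2, 0 °C to rt
Reagents that add atoms: none
Why: Steglich esterification of an unhindered phenol; it avoids an acid chloride and the HCl that would threaten the MOM ethers.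

Step 8
Reactants: 11 4-geranyl-3,5-bis(methoxymethoxy)phenyl 3,4-bis(methoxymethoxy)benzoate
Product: 12 4-{1-[4-geranyl-3,5-bis(methoxymethoxy)phenoxy]ethenyl}-1,2-bis(methoxymethoxy)benzene
Conditions: Cp2TiMe2 (3 equiv), toluene/THF, 65 °C, dark; filtration through basic alumina
Reagents that add atoms: dimethyltitanocene, C[Ti](C)(C1C=CC=C1)C1C=CC=C1
Why: Petasis methylenation of an ester; Cp2Ti=CH2 formed on heating adds to the carbonyl and the oxatitanacyclobutane collapses to the enol ether, a conversion established for aryl benzoates, and trisubstituted alkenes and acetals do not react.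

Step 9
Reactants: 12 4-{1-[4-geranyl-3,5-bis(methoxymethoxy)phenoxy]ethenyl}-1,2-bis(methoxymethoxy)benzene
Product: 14 3-geranyl-2,4-bis(methoxymethoxy)-6-({1-[3,4-bis(methoxymethoxy)phenyl]ethenyl}oxy)benzaldehyde, via aryllithium 13 (not isolated)
Conditions: n-BuLi, TMEDA, Et2O, −20 to 0 °C; DMF, −78 °C to rt; then H2O; base-washed silica
Reagents that add atoms: N,N-dimethylformamide, CN(C)C=O
Why: Directed ortho-metalation and formylation; the two open ring-A positions are equivalent and each lies between two oxygens, so they should be more acidic than ring-B positions beside a single MOM ether, and DMF traps the aryllithium as a hemiaminal alkoxide that releases the aldehyde on quench.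

Step 10
Reactants: 14 3-geranyl-2,4-bis(methoxymethoxy)-6-({1-[3,4-bis(methoxymethoxy)phenyl]ethenyl}oxy)benzaldehyde
Product: 15 (2S)-2-[3,4-bis(methoxymethoxy)phenyl]-6-geranyl-5,7-bis(methoxymethoxy)-2,3-dihydro-4H-chromen-4-one
Conditions: [Rh(nbd)2]BF4 (5 mol %), MeO-BIPHEP (5.5 mol %, the antipode that furnishes the 2S product), H2 activation then Ar purge, 2,6-di-tert-butyl-4-methylpyridine (10 mol %), 1,2-dichloroethane, 60 °C
Reagents that add atoms: none
Why: Proposed new method: cationic monovalent rhodium, freed of norbornadiene by hydrogenation, should bind the electron-rich vinyl ether of 14 and insert into the formyl C–H bond to give a trivalent acyl rhodium hydride with the alkene cis to the hydride; the hydride moves to C2, the metal takes the terminal carbon C3, and the seven-membered acyl rhodacycle reductively eliminates to form C3–C4. The closest known reaction type is the rhodium–bisphosphine enantioselective intramolecular hydroacylation of 1,1-disubstituted alkenes in ortho-vinyl- and ortho-allyl-benzaldehydes, which gives β-substituted indanones and six-membered benzo-fused ketones; an aldehyde with an ortho 1-arylvinyloxy group has not been used. Ring C closes in the 6-endo mode, both alkene carbons ending in the ring. C2 is set in the hydride transfer, the C2-symmetric ligand pocket choosing the alkene face, and it is not touched afterwards because the medium is neutral. Regiochemistry is needed: the opposite insertion would put rhodium on a fully substituted carbon and lead to a 2-aryl-2-methylbenzofuranone, but that insertion is reversible and reductive elimination at a tertiary centre is slow, so the chromanone channel should prevail. Chemoselectivity follows from the substrate, since the trisubstituted geranyl alkenes are hindered and cannot reach the acyl metal through any unstrained ring, and the alkene has no allylic hydrogen to isomerise. The MOM cap on O5 keeps the metal from resting as a phenoxide chelate on the wrong side of the acyl group, and the hindered pyridine removes traces of acid that would hydrolyse the enol ether or trigger its addition to the aldehyde.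

Step 11
Reactants: 15 (2S)-2-[3,4-bis(methoxymethoxy)phenyl]-6-geranyl-5,7-bis(methoxymethoxy)-2,3-dihydro-4H-chromen-4-one
Product: 16 nymphaeol A, (2S)-2-(3,4-dihydroxyphenyl)-6-geranyl-5,7-dihydroxy-2,3-dihydro-4H-chromen-4-one
Conditions: 3 M HCl (aq)/MeOH, 40 °C
Reagents that add atoms: none
Why: Acid-catalysed acetal exchange removes the four aryl MOM ethers, the carbonyl-flanked C5 ether first; such conditions are routine for prenylated flavanones, and C2 is not exposed to base.

## Compound list

1 | phloroglucinol (benzene-1,3,5-triol) | Oc1cc(O)cc(O)c1 | starting material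
2 | 3,5-bis(methoxymethoxy)phenol | COCOc1cc(O)cc(OCOC)c1 | intermediate
3 | [3,5-bis(methoxymethoxy)phenoxy]triisopropylsilane | COCOc1cc(OCOC)cc(O[Si](C(C)C)(C(C)C)C(C)C)c1 | intermediate
4 | geranyl bromide, (2E)-1-bromo-3,7-dimethylocta-2,6-diene | CC(C)=CCC/C(C)=C/CBr | starting material
5 | [2,6-bis(methoxymethoxy)-4-(triisopropylsilyloxy)phenyl]lithium | [Li]c1c(OCOC)cc(O[Si](C(C)C)(C(C)C)C(C)C)cc1OCOC | intermediate (not isolated)
6 | [4-geranyl-3,5-bis(methoxymethoxy)phenoxy]triisopropylsilane | CC(C)=CCC/C(C)=C/Cc1c(OCOC)cc(O[Si](C(C)C)(C(C)C)C(C)C)cc1OCOC | intermediate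
7 | 4-geranyl-3,5-bis(methoxymethoxy)phenol | CC(C)=CCC/C(C)=C/Cc1c(OCOC)cc(O)cc1OCOC | intermediate
8 | 3,4-dihydroxybenzoic acid | OC(=O)c1ccc(O)c(O)c1 | starting material
9 | methoxymethyl 3,4-bis(methoxymethoxy)benzoate | COCOC(=O)c1ccc(OCOC)c(OCOC)c1 | intermediate
10 | 3,4-bis(methoxymethoxy)benzoic acid | OC(=O)c1ccc(OCOC)c(OCOC)c1 | intermediate
11 | 4-geranyl-3,5-bis(methoxymethoxy)phenyl 3,4-bis(methoxymethoxy)benzoate | CC(C)=CCC/C(C)=C/Cc1c(OCOC)cc(OC(=O)c2ccc(OCOC)c(OCOC)c2)cc1OCOC | intermediate
12 | 4-{1-[4-geranyl-3,5-bis(methoxymethoxy)phenoxy]ethenyl}-1,2-bis(methoxymethoxy)benzene | CC(C)=CCC/C(C)=C/Cc1c(OCOC)cc(OC(=C)c2ccc(OCOC)c(OCOC)c2)cc1OCOC | intermediate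
13 | [3-geranyl-2,4-bis(methoxymethoxy)-6-({1-[3,4-bis(methoxymethoxy)phenyl]ethenyl}oxy)phenyl]lithium | CC(C)=CCC/C(C)=C/Cc1c(OCOC)cc(OC(=C)c2ccc(OCOC)c(OCOC)c2)c([Li])c1OCOC | intermediate (not isolated)
14 | 3-geranyl-2,4-bis(methoxymethoxy)-6-({1-[3,4-bis(methoxymethoxy)phenyl]ethenyl}oxy)benzaldehyde | CC(C)=CCC/C(C)=C/Cc1c(OCOC)cc(OC(=C)c2ccc(OCOC)c(OCOC)c2)c(C=O)c1OCOC | intermediate
15 | (2S)-2-[3,4-bis(methoxymethoxy)phenyl]-6-geranyl-5,7-bis(methoxymethoxy)-2,3-dihydro-4H-chromen-4-one | CC(C)=CCC/C(C)=C/Cc1c(OCOC)cc2c(c1OCOC)C(=O)C[C@@H](c1ccc(OCOC)c(OCOC)c1)O2 | intermediate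
16 | nymphaeol A, (2S)-2-(3,4-dihydroxyphenyl)-6-geranyl-5,7-dihydroxy-2,3-dihydro-4H-chromen-4-one | CC(C)=CCC/C(C)=C/Cc1c(O)cc2c(c1O)C(=O)C[C@@H](c1ccc(O)c(O)c1)O2 | target

## Count and risks

Total step count: 11. Longest linear sequence: 9 steps (steps 1–4 and 7–11, from phloroglucinol 1); the ring-B branch (steps 5–6) joins at step 7.

**Step 10 (key step).** Several processes may defeat it.
- Decarbonylation of the acyl rhodium hydride may outrun the slow closure through a seven-membered metallacycle.
- Insertion with the opposite regiochemistry would lead to the five-membered ketone.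
- Trace acid may trigger addition of the enol ether to the aldehyde or hydrolysis of the enol ether.
- Facial selection on a 1-aryl-1-aryloxy alkene may be poor.

The fallback uses known chemistry, sets out from phenol 7 and returns at 15. Magnesium-mediated ortho-formylation (MgCl2, Et3N, paraformaldehyde, MeCN) should give 5-geranyl-2-hydroxy-4,6-bis(methoxymethoxy)benzaldehyde F1. MeMgBr would convert it into 4-geranyl-2-(1-hydroxyethyl)-3,5-bis(methoxymethoxy)phenol F2, and MnO2 would oxidise that to 1-[3-geranyl-6-hydroxy-2,4-bis(methoxymethoxy)phenyl]ethan-1-one F3. Dimethylformamide dimethyl acetal would give (2E)-3-(dimethylamino)-1-[3-geranyl-6-hydroxy-2,4-bis(methoxymethoxy)phenyl]prop-2-en-1-one F4, which closes with loss of dimethylamine (AcOH, EtOH, warm) to 6-geranyl-5,7-bis(methoxymethoxy)-4H-chromen-4-one F5. Enantioselective conjugate addition of [3,4-bis(methoxymethoxy)phenyl]boronic acid F6, prepared separately, would then give 15; the catalyst would be Pd(OCOCF3)2 with a chiral pyridine–oxazoline ligand, or a rhodium–chiral diene complex.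

**Step 9.** Deprotonation may occur on ring B beside a single MOM ether, and n-BuLi may add to the α-aryloxystyrene; either would consume the base and erode the yield of ring-A aldehyde. The fallback replaces deprotonation by halogen–lithium exchange; it sets out from 7 and returns at the aryllithium 13. Bromination with NBS (CH2Cl2, −78 °C) should give 2-bromo-4-geranyl-3,5-bis(methoxymethoxy)phenol F7. Steglich esterification with 10 would give 2-bromo-4-geranyl-3,5-bis(methoxymethoxy)phenyl 3,4-bis(methoxymethoxy)benzoate F8, and Petasis methylenation would give 4-{1-[2-bromo-4-geranyl-3,5-bis(methoxymethoxy)phenoxy]ethenyl}-1,2-bis(methoxymethoxy)benzene F9. Exchange with n-BuLi at −78 °C would then give 13, which DMF converts into 14 as in the main route.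

**Step 8.** Methylenation of the electron-rich benzoate may stall, and the enol ether may hydrolyse back to 7 on acidic surfaces during isolation. The fallback builds the O1–C2 bond directly; it sets out from 7 and returns at 12. Copper-mediated oxidative Chan–Lam coupling (Cu(OAc)2, pyridine, air, 4 Å molecular sieves, CH2Cl2) of 7 with {1-[3,4-bis(methoxymethoxy)phenyl]ethenyl}boronic acid F10, prepared separately, would give 12 and bypass steps 7 and 8.

**Step 11.** Protic acid may cyclise the geranyl chain onto O5 or O7 (chroman formation) and may partly racemise C2 through ring opening. The fallback removes the acetals by silyl transfer instead of protonation; it sets out from 15 and returns at 16. TMSOTf with 2,2'-bipyridyl (CH2Cl2, 0 °C) should give (2S)-6-geranyl-5,7-bis(trimethylsilyloxy)-2-[3,4-bis(trimethylsilyloxy)phenyl]-2,3-dihydro-4H-chromen-4-one F11, which water cleaves to 16 at neutral pH.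

## Further compounds

F1 | step 10 | 5-geranyl-2-hydroxy-4,6-bis(methoxymethoxy)benzaldehyde | CC(C)=CCC/C(C)=C/Cc1c(OCOC)cc(O)c(C=O)c1OCOC
F2 | step 10 | 4-geranyl-2-(1-hydroxyethyl)-3,5-bis(methoxymethoxy)phenol (racemic carbinol) | CC(C)=CCC/C(C)=C/Cc1c(OCOC)cc(O)c(C(C)O)c1OCOC
F3 | step 10 | 1-[3-geranyl-6-hydroxy-2,4-bis(methoxymethoxy)phenyl]ethan-1-one | CC(C)=CCC/C(C)=C/Cc1c(OCOC)cc(O)c(C(C)=O)c1OCOC
F4 | step 10 | (2E)-3-(dimethylamino)-1-[3-geranyl-6-hydroxy-2,4-bis(methoxymethoxy)phenyl]prop-2-en-1-one | CC(C)=CCC/C(C)=C/Cc1c(OCOC)cc(O)c(C(=O)/C=C/N(C)C)c1OCOC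
F5 | step 10 | 6-geranyl-5,7-bis(methoxymethoxy)-4H-chromen-4-one | CC(C)=CCC/C(C)=C/Cc1c(OCOC)cc2occc(=O)c2c1OCOC
F6 | step 10 | [3,4-bis(methoxymethoxy)phenyl]boronic acid | COCOc1ccc(B(O)O)cc1OCOC
F7 | step 9 | 2-bromo-4-geranyl-3,5-bis(methoxymethoxy)phenol | CC(C)=CCC/C(C)=C/Cc1c(OCOC)cc(O)c(Br)c1OCOC
F8 | step 9 | 2-bromo-4-geranyl-3,5-bis(methoxymethoxy)phenyl 3,4-bis(methoxymethoxy)benzoate | CC(C)=CCC/C(C)=C/Cc1c(OCOC)cc(OC(=O)c2ccc(OCOC)c(OCOC)c2)c(Br)c1OCOC
F9 | step 9 | 4-{1-[2-bromo-4-geranyl-3,5-bis(methoxymethoxy)phenoxy]ethenyl}-1,2-bis(methoxymethoxy)benzene | CC(C)=CCC/C(C)=C/Cc1c(OCOC)cc(OC(=C)c2ccc(OCOC)c(OCOC)c2)c(Br)c1OCOC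
F10 | step 8 | {1-[3,4-bis(methoxymethoxy)phenyl]ethenyl}boronic acid | COCOc1ccc(C(=C)B(O)O)cc1OCOC
F11 | step 11 | (2S)-6-geranyl-5,7-bis(trimethylsilyloxy)-2-[3,4-bis(trimethylsilyloxy)phenyl]-2,3-dihydro-4H-chromen-4-one | CC(C)=CCC/C(C)=C/Cc1c(O[Si](C)(C)C)cc2c(c1O[Si](C)(C)C)C(=O)C[C@@H](c1ccc(O[Si](C)(C)C)c(O[Si](C)(C)C)c1)O2
A1 | alternative 1 | 6-geranyl-5,7,3',4'-tetrakis(methoxymethoxy)flavone | CC(C)=CCC/C(C)=C/Cc1c(OCOC)cc2c(c1OCOC)C(=O)C=C(c1ccc(OCOC)c(OCOC)c1)O2
A2 | alternative 1 | 4-geranyl-2-iodo-3,5-bis(methoxymethoxy)phenol | CC(C)=CCC/C(C)=C/Cc1c(OCOC)cc(O)c(I)c1OCOC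
A3 | alternative 1 | 4-ethynyl-1,2-bis(methoxymethoxy)benzene | C#Cc1ccc(OCOC)c(OCOC)c1
A4 | alternative 2 | (2S,4S)-6-geranyl-5,7,3',4'-tetrakis(methoxymethoxy)flavan-4-ol (2,4-cis) | CC(C)=CCC/C(C)=C/Cc1c(OCOC)cc2c(c1OCOC)[C@@H](O)C[C@@H](c1ccc(OCOC)c(OCOC)c1)O2
A5 | alternative 2 | (1S,3S)-1-[3,4-bis(methoxymethoxy)phenyl]-3-[2-bromo-5-geranyl-4,6-bis(methoxymethoxy)phenyl]propane-1,3-diol | CC(C)=CCC/C(C)=C/Cc1c(OCOC)cc(Br)c(c1OCOC)[C@@H](O)C[C@H](O)c1ccc(OCOC)c(OCOC)c1
A6 | alternative 3 | (2S)-7-O-triisopropylsilyl-3',4'-bis-O-(methoxymethyl)nymphaeol A | CC(C)=CCC/C(C)=C/Cc1c(O[Si](C(C)C)(C(C)C)C(C)C)cc2c(c1O)C(=O)C[C@@H](c1ccc(OCOC)c(OCOC)c1)O2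
A7 | alternative 3 | (2S)-6-(2-diazoacetyl)-2-[3,4-bis(methoxymethoxy)phenyl]-2,3-dihydro-4H-pyran-4-one | [N-]=[N+]=CC(=O)C1=CC(=O)C[C@@H](c2ccc(OCOC)c(OCOC)c2)O1
A8 | alternative 3 | triisopropyl{[(4E)-5,9-dimethyldeca-4,8-dien-1-yn-1-yl]oxy}silane | CC(C)=CCC/C(C)=C/CC#CO[Si](C(C)C)(C(C)C)C(C)C
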